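(The readings are simulated with made-up constants; noise was put on by code.)

**Open balance.** The target in Tuesday's run reads 41.2 % at 20.0 min and 40.4 % at 30.0 min. That change lies inside the scatter of 1 percentage point, so the readings are taken as a plateau of 40.8 %, a reading of the yield of target in Tuesday's run. The open balance of Tuesday's run, the part of the charge in neither target nor intermediate C, falls from 51.9 % at 10.0 min to 14.6 % at 30.0 min. Read as a first-order loss, this gives k = 0.0634 /min.

| flask | starting material | remark | time |
|---|---|---|---|
| Tuesday's | 0.75 M | run made earlier |  |
| flask | 1.5 M |  | 2.5 h |

Tuesday's run (percent of the starting material charged)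

| time / min | target / % | intermediate C / % |
|---|---|---|
| 4.00 | 17.2 | 0.1 |
| 10.0 | 35.6 | 12.5 |
| 20.0 | 41.2 | 32.3 |
| 30.0 | 40.4 | 45.0 |

(scatter of a reading: 1 percentage point)



1. the target standing at 2.5 h, as a percentage of the starting material charged
2. the intermediate C standing at 2.5 h, as a percentage of the starting material charged
3. amount of target if the flask were left three thousand times as long, in percent of the starting material charged

**One number.** For the new flask, N = k·t = 9.51, the lifetimes of the open balance that fit into the run. The time 2.5 h is far longer than the lifetime 15.8 min, so e^−N is 0.00741 %. The reckoning therefore reads the plateau: target 40.8 %, intermediate C 59.2 %, and the same target after the long wait.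

**The test.** N estimates how far the open balance falls, not how the charge splits. Tuesday's run has one concentration and shows no order, so k and the plateau carry to twice the [starting material] only as assumptions.

**Forecast.** The forecast gives target 12 %, intermediate C 80 % and 12 % after the long wait: “I expect mostly C with modest target”. The reckoning here puts target higher.

**Result.** starting material ⇌ intermediate A (K = 2.30, k = 0.00540 /s); intermediate A → target (k = 0.00330 /s); intermediate A → intermediate B (k = 0.00450 /s); intermediate B → intermediate C (k = 3.20 × 10⁻⁴ /s); intermediate C ⇌ intermediate D (K = 0.130, k = 0.00750 /s); intermediate B → intermediate E (k = 0.00330 /s); intermediate E → intermediate C (k = 0.00210 /s)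

The flask gives target 42.3 %, intermediate C 51.1 % and 42.3 % after the long wait. With N = 9.51, e^−N is 0.00741 %, yet 6.60 % stays outside target and intermediate C, and intermediate D stands at 6.64 %. The same flask read at 40 min has N = 2.54, so e^−N is 7.92 %, and intermediates D and E together hold 8.45 %.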